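Slowness sits at the head of this scheme: the first step makes intermediate A at a modest pace, and it spends reagent, which target needs as well.

    substrate + reagent → intermediate A (k1 = 0.17 L mol⁻¹ min⁻¹)
    intermediate A ⇌ intermediate B (K2 = 2.1, k2 = 0.051 min⁻¹)
    reagent + intermediate B → intermediate C (k3 = 0.45 L mol⁻¹ min⁻¹)
    reagent + intermediate A → target (k4 = 0.18 L mol⁻¹ min⁻¹)
    intermediate C → intermediate D (k5 = 0.096 min⁻¹)
    intermediate D → side product A (k6 = 0.14 min⁻¹)
    substrate + intermediate A → side product B (k7 = 0.040 L mol⁻¹ min⁻¹)

| flask | substrate | reagent | time |
|---|---|---|---|
| grey | 0.15 M | 0.240 M | 40 min |
| blue | 0.30 M | 0.240 M | 40 min |
| green | 0.60 M | 0.240 M | 40 min |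

- percent here means substrate units held: one side product B counts as two
- "hardly changes" means that all values lie within two and a half points (for a concentration: within two and a half percent of the largest)
- run time (grey): 40 min

- [target] at the end for grey, blue, green, in this order
- the shape of the row from first to last (rises, then falls / falls all the way / hardly changes / rises all the way / falls, then rises)

**Two times.** Target forms from intermediate A and reagent, so both must stand in the flask at the same moment. Each unit of intermediate A has already cost one unit of reagent. The other reagent-consuming steps draw on species that the first step must make beforehand, and the conversions of intermediate C and intermediate D take no reagent. The times to compare are therefore the run, 40 min, and the half-life of reagent under the first step, which is the natural logarithm of 2 over the rate constant times c(substrate) as charged.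

**Half-life count.** That half-life is 27.2 min in grey, 13.6 min in blue and 6.80 min in green. Green fits 5.89 of them into the run. This half-life count, the run time divided by the reagent half-life under the first step with substrate as charged, is 2.94 for blue and 1.47 for grey. Taken as a decay, the count leaves 1.69% of the reagent in green and 36.1% in grey. This hand reckoning gives no value for target. It stops at an expectation: green loses its reagent early, grey starts making intermediate A at a quarter of green's rate, and the row turns over.

**The forecast.** It gave 0.027 M, 0.03 M and 0.025 M, a row that rises, then falls, noting that in green “substrate consumes reagent quickly”.

**The flasks.** The simulation gives 0.0271 M, 0.0305 M and 0.0246 M, a row that rises, then falls, as forecast. In green, reagent stood at 13.1% of its charge at 20.0 min and, against the 1.69% from the count, at 1.76% at 40.0 min; over that second stretch target went from 3.63% to 4.09% of the substrate charged, while side product B went from 8.24% to 13.7%. In grey, with a count of 1.47 and 36.1% reckoned for substrate as charged, 38.5% of the reagent's charge remained at the end, substrate stood at 34.2% of its charge, and target climbed from 10.6% at 20.0 min to 18.1%.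

The numbers of this flask come from no measurement; what happens was integrated by code.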